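## Retrosynthetic overview

1. Target 25 ⇐ tris-O-methyl dialdehyde 24 ⇐ double ortho-formylation of diol 22 ⇐ MeLi/CeCl3 on keto ester 20, which makes both tertiary carbinols at once.
2. 20 ⇐ enone/enol triflate 19 ⇐ γ-alkylation (C-1–C-9′ bond) of silyl dienol ether 17 by the 2,4,6-trimethoxybenzylic cation from acetate 16.
3. 17 ⇐ β,γ-enone 11 ⇐ key step: dearomative Birch reductive C-methylation of tetralone acid 6, which creates the quaternary C-10 and turns the anisole ring into ring A.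
4. 6 ⇐ Friedel–Crafts closure of ring B onto the anisole ⇐ (R)-benzylsuccinate 4 ⇐ asymmetric hydrogenation of Stobbe product 3 (2-methoxybenzaldehyde + dimethyl succinate).
5. Ring order: ring B first (acylation), then ring A by dearomatisation of the arene; the aryl unit comes from 1,3,5-trimethoxybenzene.

Assumption: eudesmane locants are used (C-1 side chain, C-4 carbinol, C-5/C-10 ring fusion, C-7 hydroxyisopropyl, C-9′ benzylic carbon), and the SMILES is read as a trans-decalin with 10-Me, 4-OH and the C-7 group on one face and H-5 and the C-1 side chain on the other.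

## Route

Step 1
Reactants: 1 2-methoxybenzaldehyde; 2 dimethyl succinate
Product: 3 (3E)-3-(methoxycarbonyl)-4-(2-methoxyphenyl)but-3-enoic acid
Conditions: NaOMe, MeOH, reflux; aq. HCl
Reagents that add atoms: none
Why: Stobbe condensation gives the E half-ester through the paraconate lactone, leaving the CH2CO2H arm free for the later ring closure.

Step 2
Reactants: 3 (3E)-3-(methoxycarbonyl)-4-(2-methoxyphenyl)but-3-enoic acid
Product: 4 (3R)-3-(methoxycarbonyl)-4-(2-methoxyphenyl)butanoic acid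
Conditions: H2 (5 atm), [Rh(cod)((S,S)-Et-DuPhos)]BF4 (0.5 mol %), NaOMe (10 mol %), MeOH, 25 °C
Reagents that add atoms: none
Why: Carboxylate-directed asymmetric hydrogenation of an itaconate-type half-ester sets the future C-7 as R here (S in the target after the priority change), with the ligand antipode chosen for that sense.

Step 3
Reactants: 4 (3R)-3-(methoxycarbonyl)-4-(2-methoxyphenyl)butanoic acid
Product: 6 (2R)-8-methoxy-4-oxo-1,2,3,4-tetrahydronaphthalene-2-carboxylic acid, via keto ester 5 (not isolated)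
Conditions: P2O5/MeSO3H, 45 °C; then LiOH, THF/H2O, 0 °C; aq. HCl
Reagents that add atoms: lithium hydroxide, [Li+].[OH-]
Why: Intramolecular Friedel–Crafts acylation closes ring B at the only free ortho position, and saponification gives the acid so that C-7 is carried as a non-enolisable carboxylate through the next step.

Step 4
Reactants: 6 (2R)-8-methoxy-4-oxo-1,2,3,4-tetrahydronaphthalene-2-carboxylic acid
Product: 9 methyl (2R,4aR)-8-methoxy-4a-methyl-4-oxo-1,2,3,4,4a,7-hexahydronaphthalene-2-carboxylate, via dilithium dienolate 7 (not isolated), via lithium carboxylate 8 (not isolated)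
Conditions: Li (3.1 equiv), NH3(l)/THF, t-BuOH (1.0 equiv), −78 °C; MeI (excess), −78 °C to rt; then DMF, 40 °C
Reagents that add atoms: methyl iodide, CI
Why: Birch reductive alkylation of the aryl ketone dearomatises the anisole ring, and MeI should attack the C-10 dienolate axially on the face opposite the C-7 flap, whose equatorial carboxylate fixes the sofa of ring B, so the new methyl ends cis to the C-7 carboxyl before the carboxylate is O-methylated.

Step 5
Reactants: 9 methyl (2R,4aR)-8-methoxy-4a-methyl-4-oxo-1,2,3,4,4a,7-hexahydronaphthalene-2-carboxylate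
Product: 10 methyl (2R,4aR)-8-methoxy-4a-methyl-4-[(trifluoromethanesulfonyl)oxy]-1,2,4a,7-tetrahydronaphthalene-2-carboxylate
Conditions: KN(SiMe3)2 (1.05 equiv), PhNTf2, THF, −78 °C
Reagents that add atoms: N-phenylbis(trifluoromethanesulfonimide), O=S(=O)(N(c1ccccc1)S(=O)(=O)C(F)(F)F)C(F)(F)F
Why: The C-9 ketone can enolise only toward C-8 (C-10 is quaternary), so kinetic enolate O-triflation marks this oxygen for later hydrogenolysis while C-4 is still masked as its methyl enol ether.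

Step 6
Reactants: 10 methyl (2R,4aR)-8-methoxy-4a-methyl-4-[(trifluoromethanesulfonyl)oxy]-1,2,4a,7-tetrahydronaphthalene-2-carboxylate
Product: 11 methyl (2R,4aR,8aS)-4a-methyl-8-oxo-4-[(trifluoromethanesulfonyl)oxy]-1,2,4a,7,8,8a-hexahydronaphthalene-2-carboxylate
Conditions: (CO2H)2·2H2O, THF/H2O, 20 °C
Reagents that add atoms: water, O
Why: Mild enol ether hydrolysis unveils the C-4 ketone without conjugating the C-1/C-2 alkene, and C-5 is protonated anti to the angular methyl to give the trans ring fusion, which is also the expected thermodynamic isomer.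

Step 7
Reactants: 12 1,3,5-trimethoxybenzene; 13 3-methylbutanal
Product: 16 rac-3-methyl-1-(2,4,6-trimethoxyphenyl)butyl acetate, via aryllithium 14 (not isolated), via lithium alkoxide 15 (not isolated)
Conditions: n-BuLi, THF, 0 °C; 13, −78 °C; Ac2O, −78 to 0 °C
Reagents that add atoms: acetic anhydride, CC(=O)OC(C)=O
Why: Directed ortho-lithiation between two methoxy groups, addition to the aldehyde and in situ O-acetylation give a benzylic acetate that ionises very easily; it is used crude.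

Step 8
Reactants: 11 methyl (2R,4aR,8aS)-4a-methyl-8-oxo-4-[(trifluoromethanesulfonyl)oxy]-1,2,4a,7,8,8a-hexahydronaphthalene-2-carboxylate; 16 rac-3-methyl-1-(2,4,6-trimethoxyphenyl)butyl acetate
Product: 19 methyl (2R,4aR,5S,8aS)-4a-methyl-5-[(1S)-3-methyl-1-(2,4,6-trimethoxyphenyl)butyl]-8-oxo-4-[(trifluoromethanesulfonyl)oxy]-1,2,4a,5,8,8a-hexahydronaphthalene-2-carboxylate, via silyl dienol ether 17 (not isolated), via benzylic cation 18 (not isolated)
Conditions: TBSOTf (1.3 equiv), Et3N (1.1 equiv), CH2Cl2, −78 to 0 °C; then 16 (1.5 equiv), −78 °C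
Reagents that add atoms: none
Why: Soft enolisation at the doubly activated C-3 gives the linear dienol ether, whose γ-carbon C-1 attacks the cation in a vinylogous Mukaiyama-type alkylation anti to the axial C-10 methyl, and the open transition state with aryl anti to C-10, the isobutyl CH2 over the ring interior and H toward C-9 should give (S) at C-9′.

Step 9
Reactants: 19 methyl (2R,4aR,5S,8aS)-4a-methyl-5-[(1S)-3-methyl-1-(2,4,6-trimethoxyphenyl)butyl]-8-oxo-4-[(trifluoromethanesulfonyl)oxy]-1,2,4a,5,8,8a-hexahydronaphthalene-2-carboxylate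
Product: 20 methyl (2S,4aR,5S,8aS)-4a-methyl-5-[(1S)-3-methyl-1-(2,4,6-trimethoxyphenyl)butyl]-8-oxodecahydronaphthalene-2-carboxylate
Conditions: H2 (1 atm), PtO2, NaHCO3, EtOAc, 20 °C
Reagents that add atoms: none
Why: Catalytic hydrogenation saturates the enone alkene and hydrogenolyses the enol triflate to CH2–CH2 in one operation under neutral conditions that leave C-5 and C-7 untouched.

Step 10
Reactants: 20 methyl (2S,4aR,5S,8aS)-4a-methyl-5-[(1S)-3-methyl-1-(2,4,6-trimethoxyphenyl)butyl]-8-oxodecahydronaphthalene-2-carboxylate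
Product: 22 (1R,4S,4aR,7S,8aS)-7-(2-hydroxypropan-2-yl)-1,4a-dimethyl-4-[(1S)-3-methyl-1-(2,4,6-trimethoxyphenyl)butyl]decahydronaphthalen-1-ol, via methyl ketone 21 (not isolated)
Conditions: MeLi (6 equiv), CeCl3 (6 equiv), THF, −78 to 0 °C; aq. NH4Cl
Reagents that add atoms: methyllithium, [Li]C
Why: The weakly basic organocerium reagent adds to the ketone without enolising C-5, from the equatorial direction because the axial face is blocked by the 1,3-diaxial C-10 methyl (axial OH syn to that methyl), and adds twice to the ester to give the C-7 carbinol.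

Step 11
Reactants: 22 (1R,4S,4aR,7S,8aS)-7-(2-hydroxypropan-2-yl)-1,4a-dimethyl-4-[(1S)-3-methyl-1-(2,4,6-trimethoxyphenyl)butyl]decahydronaphthalen-1-ol
Product: 24 5-[(1S)-1-[(1S,4R,4aS,6S,8aR)-4-hydroxy-6-(2-hydroxypropan-2-yl)-4,8a-dimethyldecahydronaphthalen-1-yl]-3-methylbutyl]-2,4,6-trimethoxybenzene-1,3-dicarbaldehyde, via lithium amino alkoxide 23 (not isolated)
Conditions: n-BuLi (3.3 equiv), TMEDA, THF, 0 °C; DMF (1.0 equiv), −78 °C; s-BuLi (1.5 equiv), −78 to −30 °C; DMF (excess); aq. NH4Cl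
Reagents that add atoms: N,N-dimethylformamide, CN(C)C=O
Why: Two sequential directed ortho-metalations, each between two methoxy groups, with the first formyl group held in situ as its α-amino alkoxide, install both aldehydes while the tertiary alcohols are protected as alkoxides.

Step 12
Reactants: 24 5-[(1S)-1-[(1S,4R,4aS,6S,8aR)-4-hydroxy-6-(2-hydroxypropan-2-yl)-4,8a-dimethyldecahydronaphthalen-1-yl]-3-methylbutyl]-2,4,6-trimethoxybenzene-1,3-dicarbaldehyde
Product: 25 5-[(1S)-1-[(1S,4R,4aS,6S,8aR)-4-hydroxy-6-(2-hydroxypropan-2-yl)-4,8a-dimethyldecahydronaphthalen-1-yl]-3-methylbutyl]-2,4,6-trihydroxybenzene-1,3-dicarbaldehyde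
Conditions: LiSC6H4Me-4 (10 equiv), HMPA, 120 °C; aq. HCl
Reagents that add atoms: none
Why: Thiolate SN2 demethylation of the three aryl methyl ethers, each activated by an ortho formyl group, proceeds under basic conditions that cannot dehydrate the two tertiary alcohols.

## Compound list

1 | 2-methoxybenzaldehyde | COc1ccccc1C=O | starting material
2 | dimethyl succinate | COC(=O)CCC(=O)OC | starting material
3 | (3E)-3-(methoxycarbonyl)-4-(2-methoxyphenyl)but-3-enoic acid | COc1ccccc1/C=C(\CC(=O)O)C(=O)OC | intermediate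
4 | (3R)-3-(methoxycarbonyl)-4-(2-methoxyphenyl)butanoic acid | COc1ccccc1C[C@@H](C(=O)OC)CC(=O)O | intermediate
5 | methyl (2R)-8-methoxy-4-oxo-1,2,3,4-tetrahydronaphthalene-2-carboxylate | COc1cccc2c1C[C@@H](C(=O)OC)CC2=O | intermediate
6 | (2R)-8-methoxy-4-oxo-1,2,3,4-tetrahydronaphthalene-2-carboxylic acid | COc1cccc2c1C[C@@H](C(=O)O)CC2=O | intermediate
7 | dilithium (2R)-8-methoxy-4-oxido-1,2,3,7-tetrahydronaphthalene-2-carboxylate (dienolate, C-10 sp2) | [Li+].[Li+].[O-]C1=C2C=CCC(OC)=C2C[C@@H](C([O-])=O)C1 | intermediate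
8 | lithium (2R,4aR)-8-methoxy-4a-methyl-4-oxo-1,2,3,4,4a,7-hexahydronaphthalene-2-carboxylate | C1=CCC(OC)=C2C[C@@H](C(=O)[O-])CC(=O)[C@]12C.[Li+] | intermediate
9 | methyl (2R,4aR)-8-methoxy-4a-methyl-4-oxo-1,2,3,4,4a,7-hexahydronaphthalene-2-carboxylate | C1=CCC(OC)=C2C[C@@H](C(=O)OC)CC(=O)[C@]12C | intermediate
10 | methyl (2R,4aR)-8-methoxy-4a-methyl-4-[(trifluoromethanesulfonyl)oxy]-1,2,4a,7-tetrahydronaphthalene-2-carboxylate | C1=CCC(OC)=C2C[C@@H](C(=O)OC)C=C(OS(=O)(=O)C(F)(F)F)[C@]12C | intermediate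
11 | methyl (2R,4aR,8aS)-4a-methyl-8-oxo-4-[(trifluoromethanesulfonyl)oxy]-1,2,4a,7,8,8a-hexahydronaphthalene-2-carboxylate | C1=CCC(=O)[C@H]2C[C@@H](C(=O)OC)C=C(OS(=O)(=O)C(F)(F)F)[C@]12C | intermediate
12 | 1,3,5-trimethoxybenzene | COc1cc(OC)cc(OC)c1 | starting material
13 | 3-methylbutanal | CC(C)CC=O | starting material
14 | (2,4,6-trimethoxyphenyl)lithium | [Li]c1c(OC)cc(OC)cc1OC | intermediate
15 | lithium 3-methyl-1-(2,4,6-trimethoxyphenyl)butan-1-olate (racemic) | CC(C)CC([O-])c1c(OC)cc(OC)cc1OC.[Li+] | intermediate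
16 | rac-3-methyl-1-(2,4,6-trimethoxyphenyl)butyl acetate | CC(C)CC(OC(C)=O)c1c(OC)cc(OC)cc1OC | intermediate
17 | methyl (2R,4aR,8aS)-8-[(tert-butyldimethylsilyl)oxy]-4a-methyl-4-[(trifluoromethanesulfonyl)oxy]-1,2,4a,8a-tetrahydronaphthalene-2-carboxylate | C1=CC=C(O[Si](C)(C)C(C)(C)C)[C@H]2C[C@@H](C(=O)OC)C=C(OS(=O)(=O)C(F)(F)F)[C@]12C | intermediate
18 | 3-methyl-1-(2,4,6-trimethoxyphenyl)butan-1-ylium (benzylic cation) | CC(C)C[CH+]c1c(OC)cc(OC)cc1OC | intermediate
19 | methyl (2R,4aR,5S,8aS)-4a-methyl-5-[(1S)-3-methyl-1-(2,4,6-trimethoxyphenyl)butyl]-8-oxo-4-[(trifluoromethanesulfonyl)oxy]-1,2,4a,5,8,8a-hexahydronaphthalene-2-carboxylate | CC(C)C[C@H](c1c(OC)cc(OC)cc1OC)[C@@H]1C=CC(=O)[C@H]2C[C@@H](C(=O)OC)C=C(OS(=O)(=O)C(F)(F)F)[C@]12C | intermediate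
20 | methyl (2S,4aR,5S,8aS)-4a-methyl-5-[(1S)-3-methyl-1-(2,4,6-trimethoxyphenyl)butyl]-8-oxodecahydronaphthalene-2-carboxylate | CC(C)C[C@H](c1c(OC)cc(OC)cc1OC)[C@@H]1CCC(=O)[C@H]2C[C@@H](C(=O)OC)CC[C@]12C | intermediate
21 | 1-[(2S,4aR,5S,8R,8aS)-8-hydroxy-4a,8-dimethyl-5-[(1S)-3-methyl-1-(2,4,6-trimethoxyphenyl)butyl]decahydronaphthalen-2-yl]ethanone (present as its lithium alkoxide) | CC(C)C[C@H](c1c(OC)cc(OC)cc1OC)[C@@H]1CC[C@@](C)(O)[C@H]2C[C@@H](C(C)=O)CC[C@]12C | intermediate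
22 | (1R,4S,4aR,7S,8aS)-7-(2-hydroxypropan-2-yl)-1,4a-dimethyl-4-[(1S)-3-methyl-1-(2,4,6-trimethoxyphenyl)butyl]decahydronaphthalen-1-ol | CC(C)C[C@H](c1c(OC)cc(OC)cc1OC)[C@@H]1CC[C@@](C)(O)[C@H]2C[C@@H](C(C)(C)O)CC[C@]12C | intermediate
23 | trilithium salt of the mono-formylation adduct (aryl CH(O−)NMe2 at C-3 of the arene, both tertiary alkoxides) | CC(C)C[C@H](c1c(OC)c(C([O-])N(C)C)c(OC)cc1OC)[C@@H]1CC[C@@](C)([O-])[C@H]2C[C@@H](C(C)(C)[O-])CC[C@]12C.[Li+].[Li+].[Li+] | intermediate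
24 | 5-[(1S)-1-[(1S,4R,4aS,6S,8aR)-4-hydroxy-6-(2-hydroxypropan-2-yl)-4,8a-dimethyldecahydronaphthalen-1-yl]-3-methylbutyl]-2,4,6-trimethoxybenzene-1,3-dicarbaldehyde | CC(C)C[C@H](c1c(OC)c(C=O)c(OC)c(C=O)c1OC)[C@@H]1CC[C@@](C)(O)[C@H]2C[C@@H](C(C)(C)O)CC[C@]12C | intermediate
25 | 5-[(1S)-1-[(1S,4R,4aS,6S,8aR)-4-hydroxy-6-(2-hydroxypropan-2-yl)-4,8a-dimethyldecahydronaphthalen-1-yl]-3-methylbutyl]-2,4,6-trihydroxybenzene-1,3-dicarbaldehyde | CC(C)C[C@H](c1c(O)c(C=O)c(O)c(C=O)c1O)[C@@H]1CC[C@@](C)(O)[C@H]2C[C@@H](C(C)(C)O)CC[C@]12C | target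

## Step count and risks

Total step count: 12. Longest linear sequence: 11 (steps 1–6 and 8–12; step 7 is the one-step side branch).

**Steps most likely to fail**

Step 4 (Birch reductive methylation). The risks are over-reduction of the aryl ketone and a modest face selectivity at C-10, since the 1,4-relay from C-7 rests only on the chair-versus-boat preference of ring B. The fallback sets out from 6 and installs the angular methyl by conjugate addition instead.
- Hydrogenolysis of the benzylic ketone (H2, Pd/C, cat. HClO4, AcOH) gives (2S)-8-methoxy-1,2,3,4-tetrahydronaphthalene-2-carboxylic acid F1.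
- Ordinary Birch reduction (Li, NH3, t-BuOH) followed by HCl in MeOH (hydrolysis, conjugation, esterification) gives methyl (2S)-8-oxo-1,2,3,4,5,6,7,8-octahydronaphthalene-2-carboxylate F2.
- Me2CuLi/BF3·OEt2 adds axially, cis to the C-7 ester, and NaOMe equilibration gives the trans-decalone methyl (2S,4aS,8aS)-4a-methyl-8-oxodecahydronaphthalene-2-carboxylate F3.
- Kinetic enolisation (LiN(i-Pr)2, Me3SiCl) and Pd(OAc)2 dehydrogenation give methyl (2S,4aR,8aS)-4a-methyl-8-oxo-1,2,3,4,4a,5,8,8a-octahydronaphthalene-2-carboxylate F4.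
- Extended silyl dienol ether formation (TBSOTf, Et3N) and alkylation with 16 as in step 8 give methyl (2S,4aR,5S,8aS)-4a-methyl-5-[(1S)-3-methyl-1-(2,4,6-trimethoxyphenyl)butyl]-8-oxo-1,2,3,4,4a,5,8,8a-octahydronaphthalene-2-carboxylate F5.
- Hydrogenation (H2, Pd/C) brings the sequence back to the route at 20.

Step 8 (γ-alkylation). The risks are α- versus γ-attack at a carbon next to a quaternary centre and the C-9′ configuration, which depends on an open transition state. The fallback sets out from 12 and fixes C-9′ by reagent control through a planar-chiral benzylic cation.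
- Acylation of 12 with 3-methylbutanoyl chloride (SnCl4) gives 3-methyl-1-(2,4,6-trimethoxyphenyl)butan-1-one F6.
- Oxazaborolidine reduction ((S)-Me-CBS, BH3·SMe2) gives (1R)-3-methyl-1-(2,4,6-trimethoxyphenyl)butan-1-ol F7.
- Acetylation (Ac2O, DMAP) gives (1R)-3-methyl-1-(2,4,6-trimethoxyphenyl)butyl acetate F8.
- Heating with Cr(CO)6 gives the single tricarbonyl(η6-arene) complex of zerovalent chromium, tricarbonyl[(1R)-3-methyl-1-(2,4,6-trimethoxyphenyl)butyl acetate]chromium F9; the two arene faces are equivalent.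
- BF3·OEt2-mediated reaction of F9 with 17 (made from 11 as in step 8) proceeds with exo loss of acetate and exo attack, that is with retention, to give the tricarbonylchromium complex of 19, F10.
- Decomplexation with I2 comes back to the route at 19.

Step 11 (double formylation). The risk is that the second directed metalation stalls next to the hindered side chain. The fallback sets out from 22 and uses halogenation and halogen–metal exchange.
- NBS (2.1 equiv, MeCN, 0 °C) gives (1R,4S,4aR,7S,8aS)-4-[(1S)-1-(3,5-dibromo-2,4,6-trimethoxyphenyl)-3-methylbutyl]-7-(2-hydroxypropan-2-yl)-1,4a-dimethyldecahydronaphthalen-1-ol F11.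
- Excess t-BuLi (THF, −78 °C; alkoxide formation and double bromine–lithium exchange) followed by DMF comes back to the route at 24.

## Further compounds

F1 | step 4 | (2S)-8-methoxy-1,2,3,4-tetrahydronaphthalene-2-carboxylic acid | COc1cccc2c1C[C@@H](C(=O)O)CC2
F2 | step 4 | methyl (2S)-8-oxo-1,2,3,4,5,6,7,8-octahydronaphthalene-2-carboxylate | O=C1CCCC2=C1C[C@@H](C(=O)OC)CC2
F3 | step 4 | methyl (2S,4aS,8aS)-4a-methyl-8-oxodecahydronaphthalene-2-carboxylate | C1CCC(=O)[C@H]2C[C@@H](C(=O)OC)CC[C@]12C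
F4 | step 4 | methyl (2S,4aR,8aS)-4a-methyl-8-oxo-1,2,3,4,4a,5,8,8a-octahydronaphthalene-2-carboxylate | C1C=CC(=O)[C@H]2C[C@@H](C(=O)OC)CC[C@]12C
F5 | step 4 | methyl (2S,4aR,5S,8aS)-4a-methyl-5-[(1S)-3-methyl-1-(2,4,6-trimethoxyphenyl)butyl]-8-oxo-1,2,3,4,4a,5,8,8a-octahydronaphthalene-2-carboxylate | CC(C)C[C@H](c1c(OC)cc(OC)cc1OC)[C@@H]1C=CC(=O)[C@H]2C[C@@H](C(=O)OC)CC[C@]12C
F6 | step 8 | 3-methyl-1-(2,4,6-trimethoxyphenyl)butan-1-one | CC(C)CC(=O)c1c(OC)cc(OC)cc1OC
F7 | step 8 | (1R)-3-methyl-1-(2,4,6-trimethoxyphenyl)butan-1-ol | CC(C)C[C@@H](O)c1c(OC)cc(OC)cc1OC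
F8 | step 8 | (1R)-3-methyl-1-(2,4,6-trimethoxyphenyl)butyl acetate | CC(C)C[C@@H](OC(C)=O)c1c(OC)cc(OC)cc1OC
F9 | step 8 | tricarbonyl[η6-(1R)-3-methyl-1-(2,4,6-trimethoxyphenyl)butyl acetate]chromium | CC(C)C[C@@H](OC(C)=O)c1c(OC)cc(OC)cc1OC.[Cr].[C-]#[O+].[C-]#[O+].[C-]#[O+]
F10 | step 8 | tricarbonylchromium η6-arene complex of 19 | CC(C)C[C@H](c1c(OC)cc(OC)cc1OC)[C@@H]1C=CC(=O)[C@H]2C[C@@H](C(=O)OC)C=C(OS(=O)(=O)C(F)(F)F)[C@]12C.[Cr].[C-]#[O+].[C-]#[O+].[C-]#[O+]
F11 | step 11 | (1R,4S,4aR,7S,8aS)-4-[(1S)-1-(3,5-dibromo-2,4,6-trimethoxyphenyl)-3-methylbutyl]-7-(2-hydroxypropan-2-yl)-1,4a-dimethyldecahydronaphthalen-1-ol | CC(C)C[C@H](c1c(OC)c(Br)c(OC)c(Br)c1OC)[C@@H]1CC[C@@](C)(O)[C@H]2C[C@@H](C(C)(C)O)CC[C@]12C
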